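**Retrosynthetic overview**
- Target ⇒ its 5‑O‑TBS ether ⇒ cut C2–O1 to an open 2'-hydroxychalcone. Ring C closes last, by a catalytic enantioselective, chalcone‑isomerase‑type 6‑endo oxa‑Michael addition on the plain, unactivated enone. This one step sets C2 as S.
- The two ortho oxygens of the chalcone A ring are told apart by their history. The free OH of the bought acetophenone ends as 5‑OH and is held as a TBS ether. The crowded ortho‑OMe is unmasked by chelation‑controlled BCl3 cleavage and becomes O1, so only the 7,8‑dimethoxy isomer can form.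
- Chalcone ⇒ cut Cα=Cβ: Claisen–Schmidt condensation of 6‑hydroxy‑2,3,4‑trimethoxyacetophenone with 2,6‑dimethoxybenzaldehyde.
- Ring order: A and B are bought intact, and C is the only ring formed.

Assumption: the facial sense of the quinidine‑derived catalyst is taken by analogy with cinchona‑thiourea conjugate additions to chalcones (quinine series Re face, quinidine series Si face of Cβ); it is checked on the final product by ECD and chiral HPLC, and the quinine‑derived pseudo‑enantiomer is the drop‑in switch.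

**Step 1**
Reactants: 1 1‑(6‑hydroxy‑2,3,4‑trimethoxyphenyl)ethanone; 2 2,6‑dimethoxybenzaldehyde
Product: 3 (E)‑3‑(2,6‑dimethoxyphenyl)‑1‑(6‑hydroxy‑2,3,4‑trimethoxyphenyl)prop‑2‑en‑1‑one
Conditions: KOH (6 equiv, 50% aq), EtOH, rt, 36 h; then 1 M HCl, 0 °C, pH 4; recryst. EtOH
Reagents that add atoms: none
Why: Claisen–Schmidt (crossed aldol) condensation: the methyl‑ketone enolate adds to the non‑enolisable aldehyde and E1cB loss of water gives the thermodynamic (E)‑enone, while the strongly basic medium holds the product as its ring‑open phenolate so that closure through the free OH stays minor; no stereocentre is formed.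

**Step 2**
Reactants: 3 (E)‑3‑(2,6‑dimethoxyphenyl)‑1‑(6‑hydroxy‑2,3,4‑trimethoxyphenyl)prop‑2‑en‑1‑one
Product: 4 (E)‑1‑[6‑(tert‑butyldimethylsilyloxy)‑2,3,4‑trimethoxyphenyl]‑3‑(2,6‑dimethoxyphenyl)prop‑2‑en‑1‑one
Conditions: TBSOTf (1.3 equiv), 2,6‑lutidine (2.0 equiv), CH2Cl2, 0 °C → rt, 2 h
Reagents that add atoms: tert‑butyldimethylsilyl triflate (TBSOTf), CC(C)(C)[Si](C)(C)OS(=O)(=O)C(F)(F)F
Why: O‑Silylation with a silyl triflate: the very electrophilic silicon overrides the OH···O=C hydrogen bond of the only free phenol, the ketone has no enolisable α‑hydrogen, and the oxygen that will end as 5‑OH is thereby fixed and blocked.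

**Step 3**
Reactants: 4 (E)‑1‑[6‑(tert‑butyldimethylsilyloxy)‑2,3,4‑trimethoxyphenyl]‑3‑(2,6‑dimethoxyphenyl)prop‑2‑en‑1‑one
Product: 6 (E)‑1‑[6‑(tert‑butyldimethylsilyloxy)‑2‑hydroxy‑3,4‑dimethoxyphenyl]‑3‑(2,6‑dimethoxyphenyl)prop‑2‑en‑1‑one, via dichloroboron chelate 5 (not isolated)
Conditions: BCl3 (1.0 M in CH2Cl2, 1.3 equiv), CH2Cl2, −78 → −20 °C, 1–2 h; then cold pH 7 phosphate buffer
Reagents that add atoms: none
Why: Chelation‑controlled ortho‑demethylation of an aryl ketone with BCl3: boron bridges C=O and the twisted, most Lewis‑basic 2‑OMe (a silyl ether oxygen is a poor donor and does not chelate), chloride removes the methyl group by SN2, and chelate 5 holds the enone turned away from the new oxygen until the cold neutral quench, so no closure occurs here.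

**Step 4**
Reactants: 6 (E)‑1‑[6‑(tert‑butyldimethylsilyloxy)‑2‑hydroxy‑3,4‑dimethoxyphenyl]‑3‑(2,6‑dimethoxyphenyl)prop‑2‑en‑1‑one
Product: 8 (2S)‑5‑hydroxy‑7,8,2',6'‑tetramethoxyflavanone, via 5‑O‑TBS flavanone 7 (not isolated)
Conditions: 9‑amino‑9‑deoxy‑epi‑quinidine‑derived 3,5‑bis(trifluoromethyl)phenyl thiourea (10 mol %), PhMe (0.1 M), 0 °C, 48–72 h (HPLC control, >95% conv.); then KHF2 (2.5 equiv), MeOH, 0 °C → rt, 1–2 h; chromatography, one recrystallisation (EtOH) to ≥99% ee
Reagents that add atoms: none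
Why: Proposed new method: a direct chalcone‑isomerase‑like 6‑endo‑trig intramolecular oxa‑Michael addition of an unactivated, β‑(2,6‑dimethoxyphenyl) 2'-hydroxychalcone under bifunctional cinchona‑thiourea catalysis, in which the quinuclidine takes the proton of the only free phenol while the thiourea N–H pair polarises the enone C=O, so that the phenoxide is delivered inside a chiral hydrogen‑bonded ion pair to the Si face of Cβ and sets C2 as S; the ortho silyloxy group twists the aryl ketone out of conjugation (faster closure, equilibrium on the flavanone side) and blocks the second ortho oxygen so that only the 7,8‑dimethoxy regioisomer can form; KHF2 then protonates the amine, which stops retro‑Michael racemisation, and cleaves the phenolic TBS ether at near‑neutral pH without touching C2; the closest known reaction types are the cinchona‑thiourea oxa‑Michael closure of ester‑activated alkylidene β‑keto esters to flavanones and the cinchona‑base cyclisation of 6'-substituted 2'-hydroxychalcones with moderate ee.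

**Compound list**
1 | 1‑(6‑hydroxy‑2,3,4‑trimethoxyphenyl)ethanone (2'-hydroxy‑4',5',6'-trimethoxyacetophenone) | CC(=O)c1c(O)cc(OC)c(OC)c1OC | starting material
2 | 2,6‑dimethoxybenzaldehyde | O=Cc1c(OC)cccc1OC | starting material
3 | (E)‑3‑(2,6‑dimethoxyphenyl)‑1‑(6‑hydroxy‑2,3,4‑trimethoxyphenyl)prop‑2‑en‑1‑one | COc1cc(O)c(C(=O)/C=C/c2c(OC)cccc2OC)c(OC)c1OC | intermediate
4 | (E)‑1‑[6‑(tert‑butyldimethylsilyloxy)‑2,3,4‑trimethoxyphenyl]‑3‑(2,6‑dimethoxyphenyl)prop‑2‑en‑1‑one | COc1cc(O[Si](C)(C)C(C)(C)C)c(C(=O)/C=C/c2c(OC)cccc2OC)c(OC)c1OC | intermediate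
5 | (E)‑1‑[6‑(tert‑butyldimethylsilyloxy)‑2‑(dichloroboryloxy)‑3,4‑dimethoxyphenyl]‑3‑(2,6‑dimethoxyphenyl)prop‑2‑en‑1‑one (C=O→B chelate, not isolated) | COc1cc(O[Si](C)(C)C(C)(C)C)c(C(=O)/C=C/c2c(OC)cccc2OC)c(OB(Cl)Cl)c1OC | intermediate
6 | (E)‑1‑[6‑(tert‑butyldimethylsilyloxy)‑2‑hydroxy‑3,4‑dimethoxyphenyl]‑3‑(2,6‑dimethoxyphenyl)prop‑2‑en‑1‑one | COc1cc(O[Si](C)(C)C(C)(C)C)c(C(=O)/C=C/c2c(OC)cccc2OC)c(O)c1OC | intermediate
7 | (2S)‑5‑(tert‑butyldimethylsilyloxy)‑2‑(2,6‑dimethoxyphenyl)‑7,8‑dimethoxychroman‑4‑one (not isolated) | COc1cc(O[Si](C)(C)C(C)(C)C)c2c(c1OC)O[C@H](c1c(OC)cccc1OC)CC2=O | intermediate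
8 | (2S)‑5‑hydroxy‑7,8,2',6'‑tetramethoxyflavanone | COc1cc(O)c2c(c1OC)O[C@H](c1c(OC)cccc1OC)CC2=O | target

**Total step count:** 4. **Longest linear sequence:** 4 (1 → 3 → 4 → 6 → 8).

**Steps most likely to fail, with fallbacks**

(i) The ring closure in step 4 is the riskiest. The β‑aryl group is hindered and electron‑rich, so conversion or ee may be too low.
- The fallback gives up asymmetric induction and uses racemic closure, chromatographic resolution and a racemisation recycle.
- It sets out from 6, which is closed with an achiral base (DBU 10 mol %, PhMe, rt) to the racemic 5‑O‑TBS flavanone F1.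
- Preparative chiral SFC on an immobilised amylose phase splits this into 7 and the (2R)‑5‑O‑TBS flavanone F2.
- The latter is re‑equilibrated with DBU through 6 back to the racemate and resubmitted. The silyl group keeps the regiochemistry intact during this retro‑Michael/Michael cycle.
- The route is rejoined at 7, which is desilylated with KHF2/MeOH as before.

(ii) The demethylation in step 3 may strip the TBS group or go further along the ring.
- The fallback reverses the logic and replaces differentiation by history with differentiation by sterics.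
- It sets out from 3, which is treated with excess BCl3 (2.5–3 equiv, CH2Cl2, −20 °C → rt) to give the 2',6'-dihydroxy‑3',4',2,6‑tetramethoxychalcone F3.
- TBSCl (1.05 equiv) and imidazole in CH2Cl2 at 0 °C then silylate the hydroxyl flanked by a ring hydrogen, not the one wedged between the carbonyl and the 3'-OMe.
- The route is rejoined at 6, bypassing 4 and 5.

(iii) The condensation in step 1 may be slow with the hindered, electron‑rich aldehyde, or may leak to the 5,6,7‑trimethoxyflavanone.
- The fallback changes the disconnection to the aryl–carbonyl bond, that is, transfer of an intact cinnamoyl unit onto the A ring.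
- It sets out from 2, which is condensed with malonic acid (pyridine, cat. piperidine, 90 °C, Knoevenagel–Doebner) to (E)‑2,6‑dimethoxycinnamic acid F4.
- Oxalyl chloride with cat. DMF converts this to (E)‑2,6‑dimethoxycinnamoyl chloride F5.
- Heating this with bought 3,4,5‑trimethoxyphenol (COc1cc(O)cc(OC)c1OC) in BF3·OEt2 first forms 3,4,5‑trimethoxyphenyl (E)‑2,6‑dimethoxycinnamate F6.
- That ester undergoes Fries rearrangement in the same flask to the only free ortho position. The route is rejoined at 3.

**Further compounds**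
F1 | step 4 | racemic 5‑(tert‑butyldimethylsilyloxy)‑2‑(2,6‑dimethoxyphenyl)‑7,8‑dimethoxychroman‑4‑one | COc1cc(O[Si](C)(C)C(C)(C)C)c2c(c1OC)OC(c1c(OC)cccc1OC)CC2=O
F2 | step 4 | (2R)‑5‑(tert‑butyldimethylsilyloxy)‑2‑(2,6‑dimethoxyphenyl)‑7,8‑dimethoxychroman‑4‑one | COc1cc(O[Si](C)(C)C(C)(C)C)c2c(c1OC)O[C@@H](c1c(OC)cccc1OC)CC2=O
F3 | step 3 | (E)‑1‑(2,6‑dihydroxy‑3,4‑dimethoxyphenyl)‑3‑(2,6‑dimethoxyphenyl)prop‑2‑en‑1‑one | COc1cc(O)c(C(=O)/C=C/c2c(OC)cccc2OC)c(O)c1OC
F4 | step 1 | (E)‑3‑(2,6‑dimethoxyphenyl)prop‑2‑enoic acid | OC(=O)/C=C/c1c(OC)cccc1OC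
F5 | step 1 | (E)‑3‑(2,6‑dimethoxyphenyl)prop‑2‑enoyl chloride | ClC(=O)/C=C/c1c(OC)cccc1OC
F6 | step 1 | 3,4,5‑trimethoxyphenyl (E)‑3‑(2,6‑dimethoxyphenyl)prop‑2‑enoate | COc1cc(OC(=O)/C=C/c2c(OC)cccc2OC)cc(OC)c1OC
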